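**Plan**

- Ring labels: ring A is the trioxygenated ring, ring B the para-phenylene, ring C the 1,2,3-trisubstituted ring with one OH, ring D the ortho-disubstituted ring. The three phenols travel as methyl ethers.
- Cuts, in retrosynthetic order: the CH2–CH2 bond between rings A and D (as C=C from two aryl aldehydes), the ring C–O–ring D ether bond, the CH2–CH2 bond between rings B and C (as C=C), and the ring A–O–ring B ether bond.
- Enabling feature: both carbons of the ring A–CH2–CH2–ring D bridge are benzylic, unhindered and remote from either diaryl ether oxygen. Each can therefore be carried as a formyl carbon and joined by reductive carbonyl coupling.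
- Forward order: ring A is joined to ring B (SNAr), ring C is attached (Wittig, hydrogenation), ring D is attached (SNAr), and the 17-membered ring closes at the ring A/ring D bridge. Hydrogenation and demethylation finish the route.
- Stereochemistry: the target has no stereocentre, and both alkenes made on the way are hydrogenated, so their geometry is immaterial.

Key step: step 10

Assumption: stilbenes 10 and 16 are expected as E/Z mixtures (10 drawn E, 16 drawn Z), and either isomer serves. Pinacolate 15 is drawn as a dichlorotitanium diolate of tetravalent titanium, the simplest discrete formulation of a surface-bound species.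

**Route**

Step 1
Reactants: 1 2-hydroxy-3-methoxybenzaldehyde (o-vanillin)
Product: 2 2-(benzyloxy)-3-methoxybenzaldehyde
Conditions: BnBr, K2CO3, DMF, rt
Reagents that add atoms: benzyl bromide, BrCc1ccccc1
Why: Williamson etherification of the phenoxide with a reactive benzylic bromide should be clean and masks the ring C phenol until the hydrogenolysis of step 7.

Step 2
Reactants: 2 2-(benzyloxy)-3-methoxybenzaldehyde
Product: 3 [2-(benzyloxy)-3-methoxyphenyl]methanol
Conditions: NaBH4, MeOH, 0 °C
Reagents that add atoms: none
Why: Borohydride reduction of an aryl aldehyde to the benzylic alcohol is routine and leaves both ethers untouched.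

Step 3
Reactants: 3 [2-(benzyloxy)-3-methoxyphenyl]methanol
Product: 4 [2-(benzyloxy)-3-methoxybenzyl]triphenylphosphonium bromide
Conditions: PPh3·HBr, MeCN, reflux
Reagents that add atoms: triphenylphosphine hydrobromide, [Br-].c1ccc(cc1)[PH+](c1ccccc1)c1ccccc1
Why: Acid-promoted substitution of an electron-rich benzylic alcohol by triphenylphosphine (direct phosphonium salt formation) should give the Wittig salt in one operation.

Step 4
Reactants: 5 3-hydroxy-4,5-dimethoxybenzaldehyde
Product: 6 5-(1,3-dioxolan-2-yl)-2,3-dimethoxyphenol
Conditions: HOCH2CH2OH, p-TsOH (cat.), toluene, reflux, Dean–Stark; Et3N quench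
Reagents that add atoms: ethylene glycol, OCCO
Why: Acid-catalysed acetalisation with azeotropic removal of water masks the ring A aldehyde, so that only the ring B aldehyde is free for the later Wittig reaction.

Step 5
Reactants: 6 5-(1,3-dioxolan-2-yl)-2,3-dimethoxyphenol; 7 4-fluorobenzaldehyde
Product: 8 4-[5-(1,3-dioxolan-2-yl)-2,3-dimethoxyphenoxy]benzaldehyde
Conditions: K2CO3, DMF, 130 °C
Reagents that add atoms: none
Why: Nucleophilic aromatic substitution (addition–elimination) of fluoride by the phenoxide is activated by the para formyl group, and the acetal is stable to the basic medium.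

Step 6
Reactants: 4 [2-(benzyloxy)-3-methoxybenzyl]triphenylphosphonium bromide; 8 4-[5-(1,3-dioxolan-2-yl)-2,3-dimethoxyphenoxy]benzaldehyde
Product: 10 2-[3-(4-{2-[2-(benzyloxy)-3-methoxyphenyl]ethenyl}phenoxy)-4,5-dimethoxyphenyl]-1,3-dioxolane (E/Z mixture; E isomer drawn), via phosphonium ylide 9 (not isolated)
Conditions: t-BuOK, THF, 0 °C; then 8, 0 °C to rt
Reagents that add atoms: none
Why: Wittig olefination of a non-enolisable aryl aldehyde with a semi-stabilised benzylic ylide should join rings B and C reliably, and the alkene geometry is irrelevant because step 7 saturates it.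

Step 7
Reactants: 10 stilbene acetal (E/Z mixture)
Product: 11 2-(2-{4-[5-(1,3-dioxolan-2-yl)-2,3-dimethoxyphenoxy]phenyl}ethyl)-6-methoxyphenol
Conditions: H2 (1 atm), Pd/C, EtOAc, solid NaHCO3, rt
Reagents that add atoms: none
Why: Catalytic hydrogenation over palladium on carbon should saturate the stilbene and hydrogenolyse the benzyl ether in one operation, with the acetal preserved in the neutral, buffered medium.

Step 8
Reactants: 11 2-(2-{4-[5-(1,3-dioxolan-2-yl)-2,3-dimethoxyphenoxy]phenyl}ethyl)-6-methoxyphenol; 12 2-fluorobenzaldehyde
Product: 13 2-[2-(2-{4-[5-(1,3-dioxolan-2-yl)-2,3-dimethoxyphenoxy]phenyl}ethyl)-6-methoxyphenoxy]benzaldehyde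
Conditions: Cs2CO3, DMA, 130 °C
Reagents that add atoms: none
Why: Nucleophilic aromatic substitution of the ortho-formyl-activated fluoride by the caesium phenoxide should form the hindered ring C–O–ring D ether, with the poorly ion-paired phenoxide offsetting the two ortho substituents.

Step 9
Reactants: 13 2-[2-(2-{4-[5-(1,3-dioxolan-2-yl)-2,3-dimethoxyphenoxy]phenyl}ethyl)-6-methoxyphenoxy]benzaldehyde
Product: 14 3-(4-{2-[2-(2-formylphenoxy)-3-methoxyphenyl]ethyl}phenoxy)-4,5-dimethoxybenzaldehyde
Conditions: 2 M aq. HCl, THF, rt
Reagents that add atoms: water, O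
Why: Acid-catalysed hydrolysis of the electron-rich aryl dioxolane is fast and releases the second aldehyde without affecting the methyl or diaryl ethers.

Step 10
Reactants: 14 3-(4-{2-[2-(2-formylphenoxy)-3-methoxyphenyl]ethyl}phenoxy)-4,5-dimethoxybenzaldehyde
Product: 16 macrocyclic stilbene trimethyl ether (Z isomer drawn), via titanium pinacolate 15 (not isolated)
Conditions: TiCl4, Zn, pyridine, THF, reflux; 14 added by syringe pump (high dilution); aq. K2CO3 work-up
Reagents that add atoms: none
Why: Single-electron transfer from low-valent titanium (prepared from TiCl4, tetravalent titanium, and Zn) converts both formyl groups of 14 into ketyl radicals, whose combination gives the titanium-bound pinacolate 15 and is the ring-closing C–C bond formation; loss of both oxygens to titanium at reflux then delivers the alkene. The closest known reaction type is the intramolecular McMurry coupling of aromatic dialdehydes to macrocyclic stilbenes and cyclophane alkenes. The one ring formed, the 17-membered macrocycle, closes by end-to-end reductive coupling of the two formyl carbons of the open-chain dialdehyde, the five-membered titanadioxolane of 15 being transient. No stereocentre survives, since the two carbinol centres of 15 are lost on deoxygenation and the alkene geometry (Z expected within the ring) is erased in step 11. The selectivity required is ring closure over intermolecular coupling, which slow addition at high dilution and the bend imposed by the ortho-linked rings C and D should secure, while the methyl ethers and diaryl ethers are inert to the reagent.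

Step 11
Reactants: 16 macrocyclic stilbene trimethyl ether
Product: 17 macrocyclic bis(bibenzyl) trimethyl ether
Conditions: H2 (1 atm), Pd/C, EtOAc, rt
Reagents that add atoms: none
Why: Catalytic hydrogenation of the disubstituted stilbene alkene gives the saturated CH2–CH2 bridge, and no other group in 16 is reducible under these conditions.

Step 12
Reactants: 17 macrocyclic bis(bibenzyl) trimethyl ether
Product: 18 target compound CNP0290892.0
Conditions: BBr3, CH2Cl2, −78 °C to rt; then H2O
Reagents that add atoms: none
Why: Lewis acid-mediated cleavage of aryl methyl ethers by BBr3 should remove all three methyl groups while leaving the diaryl ethers, which lack an sp3 carbon for bromide attack, intact.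

**Compound list**

1 | 2-hydroxy-3-methoxybenzaldehyde (o-vanillin) | O=Cc1cccc(OC)c1O | starting material
2 | 2-(benzyloxy)-3-methoxybenzaldehyde | O=Cc1cccc(OC)c1OCc1ccccc1 | intermediate
3 | [2-(benzyloxy)-3-methoxyphenyl]methanol | OCc1cccc(OC)c1OCc1ccccc1 | intermediate
4 | [2-(benzyloxy)-3-methoxybenzyl]triphenylphosphonium bromide | [Br-].COc1cccc(C[P+](c2ccccc2)(c2ccccc2)c2ccccc2)c1OCc1ccccc1 | intermediate
5 | 3-hydroxy-4,5-dimethoxybenzaldehyde | O=Cc1cc(O)c(OC)c(OC)c1 | starting material
6 | 5-(1,3-dioxolan-2-yl)-2,3-dimethoxyphenol | COc1cc(cc(O)c1OC)C1OCCO1 | intermediate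
7 | 4-fluorobenzaldehyde | O=Cc1ccc(F)cc1 | starting material
8 | 4-[5-(1,3-dioxolan-2-yl)-2,3-dimethoxyphenoxy]benzaldehyde | COc1cc(cc(Oc2ccc(C=O)cc2)c1OC)C1OCCO1 | intermediate
9 | [2-(benzyloxy)-3-methoxybenzylidene]triphenylphosphorane (ylide, not isolated) | COc1cccc(C=P(c2ccccc2)(c2ccccc2)c2ccccc2)c1OCc1ccccc1 | intermediate
10 | 2-[3-(4-{(E)-2-[2-(benzyloxy)-3-methoxyphenyl]ethenyl}phenoxy)-4,5-dimethoxyphenyl]-1,3-dioxolane (E/Z mixture expected; E isomer drawn) | COc1cc(cc(Oc2ccc(/C=C/c3cccc(OC)c3OCc3ccccc3)cc2)c1OC)C1OCCO1 | intermediate
11 | 2-(2-{4-[5-(1,3-dioxolan-2-yl)-2,3-dimethoxyphenoxy]phenyl}ethyl)-6-methoxyphenol | COc1cc(cc(Oc2ccc(CCc3cccc(OC)c3O)cc2)c1OC)C1OCCO1 | intermediate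
12 | 2-fluorobenzaldehyde | O=Cc1ccccc1F | starting material
13 | 2-[2-(2-{4-[5-(1,3-dioxolan-2-yl)-2,3-dimethoxyphenoxy]phenyl}ethyl)-6-methoxyphenoxy]benzaldehyde | COc1cc(cc(Oc2ccc(CCc3cccc(OC)c3Oc3ccccc3C=O)cc2)c1OC)C1OCCO1 | intermediate
14 | 3-(4-{2-[2-(2-formylphenoxy)-3-methoxyphenyl]ethyl}phenoxy)-4,5-dimethoxybenzaldehyde (acyclic dialdehyde) | COc1cc(C=O)cc(c1OC)Oc1ccc(cc1)CCc1cccc(OC)c1Oc1ccccc1C=O | intermediate
15 | macrocyclic titanium pinacolate (dichlorotitanium diolate of tetravalent titanium; carbinol configurations undefined; not isolated) | COc1cc(C4O[Ti](Cl)(Cl)OC4c2ccccc2Oc2c(OC)cccc2CCc2ccc(cc2)O3)cc3c1OC | intermediate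
16 | macrocyclic stilbene trimethyl ether, C=C between rings A and D (Z isomer drawn) | COc1cc(/C=C\c2ccccc2Oc2c(OC)cccc2CCc2ccc(cc2)O3)cc3c1OC | intermediate
17 | macrocyclic bis(bibenzyl) trimethyl ether | COc1cc2cc(c1OC)Oc1ccc(cc1)CCc1cccc(OC)c1Oc1ccccc1CC2 | intermediate
18 | CNP0290892.0, macrocyclic bis(bibenzyl) triphenol | Oc1cc2cc(c1O)Oc1ccc(cc1)CCc1cccc(O)c1Oc1ccccc1CC2 | target

**Step count**

Total steps: 12. Longest linear sequence: 10 steps (steps 1, 2, 3, 6, 7, 8, 9, 10, 11, 12, from o-vanillin).

**Steps most likely to fail**

1. Step 10. Intermolecular carbonyl coupling may outrun ring closure and give oligomers, or the reduction may stall at the pinacol stage. The fallback closes the same bond and ring by an intramolecular Wittig reaction. It sets out from 13, whose free ring D aldehyde is reduced (NaBH4, MeOH/THF, 0 °C) to the benzylic alcohol acetal F1. Treatment with PPh3·HBr in refluxing MeCN should form the phosphonium salt and, through the water released and the acid present, cleave the dioxolane, giving the formyl phosphonium bromide F2. Slow addition of F2 to NaOMe in CH2Cl2 at high dilution generates the formyl ylide F3, which should cyclise onto the ring A aldehyde. The fallback comes back to the route at 16.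

2. Step 8. Addition of the doubly ortho-substituted phenoxide to an ortho-substituted fluoroarene may be too slow, with base-induced loss of the aldehyde at the temperature needed. The fallback replaces addition–elimination by a copper-catalysed Ullmann ether coupling. It sets out from 11, which is coupled with 2-bromobenzaldehyde (CuI, copper monoiodide, picolinic acid, K3PO4, DMSO, 90 °C), a catalyst system suited to hindered phenols and ortho-substituted aryl halides. It comes back at 13 and makes no new compound (F0).

3. Step 3. The benzyl ether, twisted between two ortho substituents, may be lost under the acidic conditions, or the benzylic cation may alkylate another arene. The fallback avoids acid and changes the olefination. It sets out from 3, which an Appel bromination (CBr4, PPh3, CH2Cl2, 0 °C) converts to 2-(benzyloxy)-1-(bromomethyl)-3-methoxybenzene F4. An Arbuzov reaction (P(OEt)3, neat, 130 °C) then gives diethyl [2-(benzyloxy)-3-methoxybenzyl]phosphonate F5. Horner–Wadsworth–Emmons olefination of 8 with F5 (NaH, THF, 0 °C to rt) should give the E isomer, coming back to the route at 10.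

**Further compounds**

F1 | step 10 | {2-[2-(2-{4-[5-(1,3-dioxolan-2-yl)-2,3-dimethoxyphenoxy]phenyl}ethyl)-6-methoxyphenoxy]phenyl}methanol | COc1cc(cc(Oc2ccc(CCc3cccc(OC)c3Oc3ccccc3CO)cc2)c1OC)C1OCCO1
F2 | step 10 | {2-[2-(2-{4-[5-formyl-2,3-dimethoxyphenoxy]phenyl}ethyl)-6-methoxyphenoxy]benzyl}triphenylphosphonium bromide | [Br-].COc1cc(C=O)cc(c1OC)Oc1ccc(cc1)CCc1cccc(OC)c1Oc1ccccc1C[P+](c1ccccc1)(c1ccccc1)c1ccccc1
F3 | step 10 | formyl ylide derived from F2 (formed in the flask) | COc1cc(C=O)cc(c1OC)Oc1ccc(cc1)CCc1cccc(OC)c1Oc1ccccc1C=P(c1ccccc1)(c1ccccc1)c1ccccc1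
F0 | step 8 | none | none
F4 | step 3 | 2-(benzyloxy)-1-(bromomethyl)-3-methoxybenzene | BrCc1cccc(OC)c1OCc1ccccc1
F5 | step 3 | diethyl [2-(benzyloxy)-3-methoxybenzyl]phosphonate | CCOP(=O)(Cc1cccc(OC)c1OCc1ccccc1)OCC
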